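**Plan**

1. Locants (used for all bicyclic compounds and in the reasoning): ring A is C1(CH3)=C2H–C3H(O-aroyl)–C4H–C5(CH3)–C6H2–C7(=O), ring B is C4–C5–C8H(OH)–C9H2–C10(OH)(iPr); the target is 3S,4S,5R,8R,10R.
2. Retrosynthetic cuts, in order: the ester and silyl groups; the C1=C2 bond (dehydrogenation) and C1–CH3 (enolate methylation); C3–O and C4–H (hydroboration of a C3=C4 alkene); then C4–C5 and C2–C3 together, which opens both rings to an acyclic 1-silyloxy-1-alkenylcyclopropane carrying a terminal alkyne.
3. Enabling feature: ring A is a five-carbon unit C5–C6–C7–C1–C2 (quaternary carbon, ketone carbon, enone CH) plus a two-carbon unit C3–C4 (ester carbinol, ring-fusion CH), and C8–C9–C10 of ring B is the three-atom tether between C5 and C4.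
4. Forward: the chain is built C10, then C9/C8, then C5–C6–C7 with the cyclopropane (C1/C2), then the alkyne (C4/C3); one rhodium-catalysed (5+2) step closes ring B and ring A; ring A is then adjusted.
5. Stereochemistry: C10 comes from (R)-2-hydroxy-3-methylbutanoic acid by self-regeneration of stereocentres; C8 from a catalyst-controlled alkynylation; C5 is relayed from C8 by allylic 1,3-strain in the cycloaddition; C4 and C3 come from a syn hydroboration anti to the angular methyl group.

Key step: step 13

Remark (assumption on the chemistry): (S,S)-ProPhenol is taken to send the zinc alkynylide to the Si face of aldehyde 10, which gives 4R in 12; if the facial sense is the opposite, the (R,R)-ligand is used and nothing else changes.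

**Route**

Step 1
Reactants: 1 (R)-2-hydroxy-3-methylbutanoic acid; 2 pivalaldehyde
Product: 3 (2R,5R)-2-tert-butyl-5-(propan-2-yl)-1,3-dioxolan-4-one (cis)
Conditions: TsOH·H2O (cat.), H2SO4 (cat.), pentane, reflux, Dean–Stark; cis isomer purified
Reagents that add atoms: none
Why: Acid-catalysed acetalisation with water removal (first stage of the self-regeneration-of-stereocentres tactic) should give mainly the cis-dioxolanone, whose new acetal centre stores the configuration of the hydroxy acid carbon (the future C10) while that carbon is later planarised.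

Step 2
Reactants: 3 (2R,5R)-2-tert-butyl-5-(propan-2-yl)-1,3-dioxolan-4-one; 4 allyl bromide
Product: 6 (2R,5R)-2-tert-butyl-5-(propan-2-yl)-5-(prop-2-en-1-yl)-1,3-dioxolan-4-one, via lithium enolate 5 (not isolated)
Conditions: LiN(iPr)2 (LDA, commercial solution), THF, −78 °C; then 4, −78 → −30 °C
Reagents that add atoms: none
Why: Enolate alkylation of the chiral dioxolanone: the tert-butyl group shields one face of the planar enolate, so allyl bromide should enter trans to it and create the quaternary carbinol centre (future C10) with overall retention, the allyl group supplying C9 and C8.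

Step 3
Reactants: 6 (2R,5R)-2-tert-butyl-5-(propan-2-yl)-5-(prop-2-en-1-yl)-1,3-dioxolan-4-one
Product: 7 (2R)-2-(propan-2-yl)pent-4-ene-1,2-diol
Conditions: LiAlH4, THF, 0 °C → rt; aqueous NaOH work-up
Reagents that add atoms: none
Why: Hydride reduction of the acylal carbonyl to the primary alcohol (LiAlH4 ester reduction) collapses the acetal and frees the tertiary alcohol without touching the quaternary centre, the pivalaldehyde unit leaving as neopentyl alcohol.

Step 4
Reactants: 7 (2R)-2-(propan-2-yl)pent-4-ene-1,2-diol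
Product: 8 (2R)-2-(propan-2-yl)-1,2-bis(triethylsilyloxy)pent-4-ene
Conditions: TESOTf (2.4 equiv), 2,6-lutidine, CH2Cl2, −78 → 0 °C
Reagents that add atoms: triethylsilyl trifluoromethanesulfonate, CC[Si](CC)(CC)OS(=O)(=O)C(F)(F)F
Why: A silyl triflate with a hindered pyridine base is the standard way to silylate a tertiary alcohol, and the primary TES ether installed at the same time is the latent aldehyde from which the alkyne is made after the zinc and titanium chemistry.

Step 5
Reactants: 8 (2R)-2-(propan-2-yl)-1,2-bis(triethylsilyloxy)pent-4-ene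
Product: 10 (3R)-3-(propan-2-yl)-3,4-bis(triethylsilyloxy)butanal, via ozonide 9 (not isolated)
Conditions: O3, CH2Cl2, −78 °C; then PPh3, −78 °C → rt
Reagents that add atoms: ozone, [O-][O+]=O
Why: Ozonolysis of the only alkene with reductive work-up should give the aldehyde one carbon shorter, whose carbonyl carbon is C8 of the target, silyl ethers being inert to ozone.

Step 6
Reactants: 10 (3R)-3-(propan-2-yl)-3,4-bis(triethylsilyloxy)butanal; 11 methyl propiolate
Product: 12 methyl (4R,6R)-4-hydroxy-6-(propan-2-yl)-6,7-bis(triethylsilyloxy)hept-2-ynoate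
Conditions: (S,S)-ProPhenol (20 mol%), Me2Zn (3 equiv), Ph3P=O (40 mol%), toluene, 0–4 °C; aq. NH4Cl
Reagents that add atoms: none
Why: Zinc–ProPhenol-catalysed asymmetric alkynylation: the acidic methyl propiolate is zincated by Me2Zn and the dinuclear zinc catalyst should deliver it to the Si face of the aldehyde, setting the secondary carbinol centre (4R, the future C8) under catalyst control because the β-quaternary centre exerts little 1,3-induction.

Step 7
Reactants: 12 methyl (4R,6R)-4-hydroxy-6-(propan-2-yl)-6,7-bis(triethylsilyloxy)hept-2-ynoate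
Product: 13 methyl (4R,6R)-4-(tert-butyldimethylsilyloxy)-6-(propan-2-yl)-6,7-bis(triethylsilyloxy)hept-2-ynoate
Conditions: TBSOTf, 2,6-lutidine, CH2Cl2, −78 °C
Reagents that add atoms: tert-butyldimethylsilyl trifluoromethanesulfonate, CC(C)(C)[Si](C)(C)OS(=O)(=O)C(F)(F)F
Why: A silyl triflate with a non-nucleophilic base protects the propargylic alcohol without conjugate addition to the ynoate, which an imidazole-based protocol could cause.

Step 8
Reactants: 13 methyl (4R,6R)-4-(tert-butyldimethylsilyloxy)-6-(propan-2-yl)-6,7-bis(triethylsilyloxy)hept-2-ynoate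
Product: 14 methyl (2Z,4R,6R)-4-(tert-butyldimethylsilyloxy)-3-methyl-6-(propan-2-yl)-6,7-bis(triethylsilyloxy)hept-2-enoate
Conditions: Me2CuLi (from CuI and 2 MeLi), THF, −78 °C; MeOH then aq. NH4Cl at −78 °C
Reagents that add atoms: lithium dimethylcuprate, [Li+].C[Cu-]C
Why: syn-Carbocupration (conjugate addition of Me2CuLi to the ynoate) and cold protonation of the alkenylcuprate with retention should place the new methyl cis to the vinylic hydrogen, that is the carbinol carbon cis to the ester (Z), the silyl ether being too poor a leaving group for SN2′ allene formation.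

Step 9
Reactants: 14 methyl (2Z,4R,6R)-4-(tert-butyldimethylsilyloxy)-3-methyl-6-(propan-2-yl)-6,7-bis(triethylsilyloxy)hept-2-enoate
Product: 15 1-[(1Z,3R,5R)-3-(tert-butyldimethylsilyloxy)-2-methyl-5-(propan-2-yl)-5,6-bis(triethylsilyloxy)hex-1-en-1-yl]cyclopropan-1-ol
Conditions: EtMgBr (3.5 equiv, slow addition), Ti(OiPr)4 (0.5 equiv), THF, 0 °C → rt
Reagents that add atoms: ethylmagnesium bromide, CC[Mg]Br
Why: Kulinkovich cyclopropanation: the titanacyclopropane formed from EtMgBr and Ti(OiPr)4 acts as a 1,2-dicarbanion toward the ester carbonyl and should convert the β,β-disubstituted enoate into the 1-alkenylcyclopropanol with the Z alkene untouched, no alkyne yet being present to intercept low-valent titanium.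

Step 10
Reactants: 15 1-[(1Z,3R,5R)-3-(tert-butyldimethylsilyloxy)-2-methyl-5-(propan-2-yl)-5,6-bis(triethylsilyloxy)hex-1-en-1-yl]cyclopropan-1-ol
Product: 16 tert-butyldimethylsilyl ether of 15 (1-silyloxy-1-alkenylcyclopropane)
Conditions: TBSOTf, 2,6-lutidine, CH2Cl2, −78 → 0 °C
Reagents that add atoms: tert-butyldimethylsilyl trifluoromethanesulfonate, CC(C)(C)[Si](C)(C)OS(=O)(=O)C(F)(F)F
Why: Silylation of the tertiary but unhindered cyclopropanol with a silyl triflate at low temperature gives the oxygen-activated five-carbon unit of the cycloaddition.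

Step 11
Reactants: 16 tert-butyldimethylsilyl ether of 15
Product: 18 (2R,4R,5Z)-4-(tert-butyldimethylsilyloxy)-6-[1-(tert-butyldimethylsilyloxy)cyclopropyl]-5-methyl-2-(propan-2-yl)-2-(triethylsilyloxy)hex-5-enal, via alkoxysulfonium chloride 17 (not isolated)
Conditions: (COCl)2, DMSO, CH2Cl2, −78 → −40 °C; then Et3N, −78 °C → rt
Reagents that add atoms: none
Why: Under Swern conditions a primary triethylsilyl ether is cleaved by the chlorosulfonium reagent and oxidised in the same flask, whereas the tertiary TES and the two TBS ethers should remain, so the aldehyde arises without a separate deprotection and without acid that could open the alkenylcyclopropane.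

Step 12
Reactants: 18 (2R,4R,5Z)-4-(tert-butyldimethylsilyloxy)-6-[1-(tert-butyldimethylsilyloxy)cyclopropyl]-5-methyl-2-(propan-2-yl)-2-(triethylsilyloxy)hex-5-enal
Product: 19 (3R,5R,6Z)-5-(tert-butyldimethylsilyloxy)-7-[1-(tert-butyldimethylsilyloxy)cyclopropyl]-6-methyl-3-(propan-2-yl)-3-(triethylsilyloxy)hept-6-en-1-yne
Conditions: dimethyl (1-diazo-2-oxopropyl)phosphonate, K2CO3, MeOH, 0 °C → rt
Reagents that add atoms: dimethyl (1-diazo-2-oxopropyl)phosphonate, CC(=O)C(=[N+]=[N-])P(=O)(OC)OC
Why: Seyferth–Gilbert homologation in the Ohira–Bestmann form converts the non-enolisable α-quaternary aldehyde into the terminal alkyne under mild base that the silyl ethers and the cyclopropane tolerate.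

Step 13
Reactants: 19 (3R,5R,6Z)-5-(tert-butyldimethylsilyloxy)-7-[1-(tert-butyldimethylsilyloxy)cyclopropyl]-6-methyl-3-(propan-2-yl)-3-(triethylsilyloxy)hept-6-en-1-yne
Product: 20 cycloadduct: hydroazulene diene with C3=C4 and C6=C7(OTBS) double bonds; 5-CH3; 8-OTBS; 10-OTES; 10-iPr (5R,8R,10R)
Conditions: [Rh(CO)2Cl]2 (5 mol%), ClCH2CH2Cl (0.02 M), 80 °C; chromatography on Et3N-deactivated silica
Reagents that add atoms: none
Why: After the enyne binds to monovalent rhodium, oxidative cyclisation joins alkyne carbon C4 to the alkene terminus C5 (ring B closes 5-exo with respect to both π-bonds, as a rhodacyclopentene), the adjacent cyclopropane opens by cleavage of its C7–C2 bond (cyclopropylcarbinyl-to-homoallyl shift) to a rhodacyclooctadiene, and C(sp3)–C(sp2) reductive elimination forms C2–C3 so that ring A closes by contraction of the eight-membered metallacycle; the other order, cyclopropane cleavage before alkyne insertion, leads to the same bonds. The closest known reaction is the intramolecular [Rh(CO)2Cl]2-catalysed (5+2) cycloaddition of vinylcyclopropanes with tethered alkynes, and the 1-silyloxy group on the cyclopropane is a known accelerating substituent that also delivers C7 as an enol silane. The only new stereocentre, C5, is fixed by the alkene face that the tethered alkyne reaches: because the cyclopropyl group is cis to C8 on the Z alkene, allylic 1,3-strain holds the C8–H bond in the alkene plane, the C9 tether and the C8 silyloxy group lie on opposite faces, and bond formation on the tether face leaves the C5 methyl cis to the C8 silyloxy group (5R). The step needs the (5+2) pathway to win over alkyne oligomerisation and unproductive cyclopropane opening, which high dilution, the gem-disubstituted C10 in the tether and the oxygen-activated cyclopropane should secure; the two cyclopropane CH2 groups are equivalent, so no regiochemical issue arises there. The known limit of the reaction is approached because the alkene terminus becomes quaternary, which is why the activated cyclopropane and an elevated temperature are chosen.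

Step 14
Reactants: 20 cycloadduct (silyl enol ether)
Product: 21 ketone: hydroazulen-7-one with C3=C4 double bond; 5-CH3; 8-OTBS; 10-OTES; 10-iPr (5R,8R,10R)
Conditions: Bu4NF (1.05 equiv), AcOH (1.1 equiv), THF, −20 °C
Reagents that add atoms: none
Why: Buffered fluoride cleaves the Si–O bond of the enol silane far faster than those of the alkyl silyl ethers and C-protonation at C6 gives the ketone, acid being avoided because the C10 silyl ether is now tertiary and allylic.

Step 15
Reactants: 21 ketone
Product: 23 1-methyl ketone: 21 with CH3 at C1 (1RS;5R,8R,10R), via lithium enolate 22 (not isolated)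
Conditions: LiN(iPr)2 (LDA, commercial solution, 1.05 equiv), THF, −78 °C; then MeI, −78 → −40 °C
Reagents that add atoms: iodomethane, CI
Why: Kinetic enolate alkylation: LDA should deprotonate C1 (a CH2 flanked by CH2) in preference to C6 (a CH2 next to the quaternary C5), and methylation there adds the last skeletal carbon, the C1 configuration being irrelevant because C1 later becomes sp2.

Step 16
Reactants: 23 1-methyl ketone
Product: 24 ethylene ketal of 23 (spiro-1,3-dioxolane at C7)
Conditions: TMSOCH2CH2OTMS, TMSOTf (5 mol%), CH2Cl2, −78 → −20 °C; pyridine quench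
Reagents that add atoms: 1,2-bis(trimethylsilyloxy)ethane, C[Si](C)(C)OCCO[Si](C)(C)C
Why: Silyl-triflate-catalysed ketalisation with the bis-silyl ether of ethylene glycol at low temperature masks the ketone against borane under conditions that should be mild enough for the allylic tertiary silyl ether.

Step 17
Reactants: 24 ethylene ketal
Product: 26 alcohol: 24 with 3-OH and 4-H in place of the alkene (1RS;3S,4S,5R,8R,10R), via alkylborane 25 (not isolated)
Conditions: BH3·THF, THF, 0 °C → rt; then NaOH, H2O2, 0 °C → rt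
Reagents that add atoms: hydrogen peroxide, OO
Why: Hydroboration–oxidation: syn addition places boron at the less substituted C3 and hydrogen at C4, and attack on the face opposite the angular C5 methyl (as with steroidal ring-fusion alkenes) should give the trans ring fusion with the C3 oxygen cis to the C4 hydrogen (3S,4S) after stereoretentive oxidation.

Step 18
Reactants: 27 4-hydroxybenzoic acid
Product: 29 4-(tert-butyldimethylsilyloxy)benzoic acid, via silyl ester 28 (not isolated)
Conditions: TBSCl (2.2 equiv), imidazole, DMF, rt; then AcOH–THF–H2O (3:1:1), rt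
Reagents that add atoms: tert-butyldimethylsilyl chloride, CC(C)(C)[Si](C)(C)Cl
Why: Silylation of both acidic groups followed by selective hydrolysis of the much more labile silyl ester gives the phenol-protected acid needed for the esterification.

Step 19
Reactants: 26 alcohol; 29 4-(tert-butyldimethylsilyloxy)benzoic acid
Product: 30 ester: 3-O-[4-(tert-butyldimethylsilyloxy)benzoyl] derivative of 26
Conditions: DCC, DMAP, CH2Cl2, 0 °C → rt
Reagents that add atoms: none
Why: Steglich esterification (carbodiimide activation with DMAP acyl transfer) acylates the hindered secondary alcohol with retention at C3.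

Step 20
Reactants: 30 ester ketal
Product: 31 ketone ester: 30 with C7=O restored
Conditions: PPTS, acetone–H2O (10:1), 45 °C
Reagents that add atoms: water, O
Why: Acid-catalysed ketal hydrolysis frees the ketone, and since no allylic silyl ether remains after the hydroboration the weak acid should leave the silyl ethers and the ester intact.

Step 21
Reactants: 31 ketone ester
Product: 33 enone: 2-methyl enone C7(=O)–C1(CH3)=C2H with 3-O-aroyl; 8-OTBS; 10-OTES (3S,4S,5R,8R,10R), via trimethylsilyl enol ether 32 (not isolated)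
Conditions: TMSOTf, Et3N, CH2Cl2, 0 °C → rt; then Pd(OAc)2 (1.1 equiv), MeCN, rt
Reagents that add atoms: none
Why: Saegusa–Ito oxidation: the more substituted silyl enol ether toward C1 is oxidised by divalent palladium through an oxa-π-allyl complex and β-hydride loss from C2, and since C5 is quaternary the regioisomeric enol ether cannot eliminate, so only the 2-methyl enone can form.

Step 22
Reactants: 33 enone
Product: 34 CNP0199397.1 (target)
Conditions: HF (48% aq.), MeCN, 0 °C → rt
Reagents that add atoms: none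
Why: Fluoride-mediated global desilylation removes the aryl TBS, secondary TBS and tertiary TES ethers under non-basic conditions that should spare the aryl ester and the γ-acyloxy enone.

**Compound list**

1 | (R)-2-hydroxy-3-methylbutanoic acid | CC(C)[C@@H](O)C(=O)O | starting material
2 | pivalaldehyde (2,2-dimethylpropanal) | CC(C)(C)C=O | starting material
3 | (2R,5R)-2-tert-butyl-5-(propan-2-yl)-1,3-dioxolan-4-one | CC(C)[C@H]1O[C@@H](C(C)(C)C)OC1=O | intermediate
4 | allyl bromide | C=CCBr | starting material
5 | lithium enolate of 3 | CC(C)C1=C([O-])O[C@H](C(C)(C)C)O1.[Li+] | intermediate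
6 | (2R,5R)-2-tert-butyl-5-(propan-2-yl)-5-(prop-2-en-1-yl)-1,3-dioxolan-4-one | CC(C)[C@@]1(CC=C)O[C@@H](C(C)(C)C)OC1=O | intermediate
7 | (2R)-2-(propan-2-yl)pent-4-ene-1,2-diol | OC[C@](O)(C(C)C)CC=C | intermediate
8 | (2R)-2-(propan-2-yl)-1,2-bis(triethylsilyloxy)pent-4-ene | CC[Si](CC)(CC)OC[C@](O[Si](CC)(CC)CC)(C(C)C)CC=C | intermediate
9 | ozonide (1,2,4-trioxolane) of 8 | CC[Si](CC)(CC)OC[C@](O[Si](CC)(CC)CC)(C(C)C)CC1OCOO1 | intermediate
10 | (3R)-3-(propan-2-yl)-3,4-bis(triethylsilyloxy)butanal | CC[Si](CC)(CC)OC[C@](O[Si](CC)(CC)CC)(C(C)C)CC=O | intermediate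
11 | methyl propiolate | C#CC(=O)OC | starting material
12 | methyl (4R,6R)-4-hydroxy-6-(propan-2-yl)-6,7-bis(triethylsilyloxy)hept-2-ynoate | COC(=O)C#C[C@H](O)C[C@@](O[Si](CC)(CC)CC)(C(C)C)CO[Si](CC)(CC)CC | intermediate
13 | methyl (4R,6R)-4-(tert-butyldimethylsilyloxy)-6-(propan-2-yl)-6,7-bis(triethylsilyloxy)hept-2-ynoate | COC(=O)C#C[C@H](O[Si](C)(C)C(C)(C)C)C[C@@](O[Si](CC)(CC)CC)(C(C)C)CO[Si](CC)(CC)CC | intermediate
14 | methyl (2Z,4R,6R)-4-(tert-butyldimethylsilyloxy)-3-methyl-6-(propan-2-yl)-6,7-bis(triethylsilyloxy)hept-2-enoate | COC(=O)/C=C(/C)[C@H](O[Si](C)(C)C(C)(C)C)C[C@@](O[Si](CC)(CC)CC)(C(C)C)CO[Si](CC)(CC)CC | intermediate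
15 | 1-[(1Z,3R,5R)-3-(tert-butyldimethylsilyloxy)-2-methyl-5-(propan-2-yl)-5,6-bis(triethylsilyloxy)hex-1-en-1-yl]cyclopropan-1-ol | OC1(CC1)/C=C(/C)[C@H](O[Si](C)(C)C(C)(C)C)C[C@@](O[Si](CC)(CC)CC)(C(C)C)CO[Si](CC)(CC)CC | intermediate
16 | tert-butyldimethylsilyl ether of 15 | CC(C)(C)[Si](C)(C)OC1(CC1)/C=C(/C)[C@H](O[Si](C)(C)C(C)(C)C)C[C@@](O[Si](CC)(CC)CC)(C(C)C)CO[Si](CC)(CC)CC | intermediate
17 | alkoxydimethylsulfonium chloride from the primary oxygen of 16 | CC(C)(C)[Si](C)(C)OC1(CC1)/C=C(/C)[C@H](O[Si](C)(C)C(C)(C)C)C[C@@](O[Si](CC)(CC)CC)(C(C)C)CO[S+](C)C.[Cl-] | intermediate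
18 | (2R,4R,5Z)-4-(tert-butyldimethylsilyloxy)-6-[1-(tert-butyldimethylsilyloxy)cyclopropyl]-5-methyl-2-(propan-2-yl)-2-(triethylsilyloxy)hex-5-enal | CC(C)(C)[Si](C)(C)OC1(CC1)/C=C(/C)[C@H](O[Si](C)(C)C(C)(C)C)C[C@@](O[Si](CC)(CC)CC)(C(C)C)C=O | intermediate
19 | (3R,5R,6Z)-5-(tert-butyldimethylsilyloxy)-7-[1-(tert-butyldimethylsilyloxy)cyclopropyl]-6-methyl-3-(propan-2-yl)-3-(triethylsilyloxy)hept-6-en-1-yne (cycloaddition precursor) | C#C[C@](O[Si](CC)(CC)CC)(C(C)C)C[C@@H](O[Si](C)(C)C(C)(C)C)/C(C)=C\C1(O[Si](C)(C)C(C)(C)C)CC1 | intermediate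
20 | cycloadduct, hydroazulene diene silyl enol ether (5R,8R,10R) | C1CC=C2[C@@](C)(C=C1O[Si](C)(C)C(C)(C)C)[C@H](O[Si](C)(C)C(C)(C)C)C[C@@]2(O[Si](CC)(CC)CC)C(C)C | intermediate
21 | hydroazulen-7-one with C3=C4 alkene (5R,8R,10R) | C1CC=C2[C@@](C)(CC1=O)[C@H](O[Si](C)(C)C(C)(C)C)C[C@@]2(O[Si](CC)(CC)CC)C(C)C | intermediate
22 | lithium enolate of 21 toward C1 | C=1CC=C2[C@@](C)(CC=1[O-])[C@H](O[Si](C)(C)C(C)(C)C)C[C@@]2(O[Si](CC)(CC)CC)C(C)C.[Li+] | intermediate
23 | 1-methyl ketone (C1 epimers) | CC1CC=C2[C@@](C)(CC1=O)[C@H](O[Si](C)(C)C(C)(C)C)C[C@@]2(O[Si](CC)(CC)CC)C(C)C | intermediate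
24 | ethylene ketal of 23 | CC1CC=C2[C@@](C)(CC13OCCO3)[C@H](O[Si](C)(C)C(C)(C)C)C[C@@]2(O[Si](CC)(CC)CC)C(C)C | intermediate
25 | C3 alkylborane from 24 | CC1C[C@H](B)[C@@H]2[C@@](C)(CC13OCCO3)[C@H](O[Si](C)(C)C(C)(C)C)C[C@@]2(O[Si](CC)(CC)CC)C(C)C | intermediate
26 | C3 alcohol, trans-fused (3S,4S,5R,8R,10R) | CC1C[C@H](O)[C@@H]2[C@@](C)(CC13OCCO3)[C@H](O[Si](C)(C)C(C)(C)C)C[C@@]2(O[Si](CC)(CC)CC)C(C)C | intermediate
27 | 4-hydroxybenzoic acid | OC(=O)c1ccc(O)cc1 | starting material
28 | tert-butyldimethylsilyl 4-(tert-butyldimethylsilyloxy)benzoate | CC(C)(C)[Si](C)(C)OC(=O)c1ccc(O[Si](C)(C)C(C)(C)C)cc1 | intermediate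
29 | 4-(tert-butyldimethylsilyloxy)benzoic acid | OC(=O)c1ccc(O[Si](C)(C)C(C)(C)C)cc1 | intermediate
30 | C3 4-(tert-butyldimethylsilyloxy)benzoate of 26 | CC1C[C@H](OC(=O)c3ccc(O[Si](C)(C)C(C)(C)C)cc3)[C@@H]2[C@@](C)(CC14OCCO4)[C@H](O[Si](C)(C)C(C)(C)C)C[C@@]2(O[Si](CC)(CC)CC)C(C)C | intermediate
31 | ketone ester (C7=O, C1 epimers) | CC1C[C@H](OC(=O)c3ccc(O[Si](C)(C)C(C)(C)C)cc3)[C@@H]2[C@@](C)(CC1=O)[C@H](O[Si](C)(C)C(C)(C)C)C[C@@]2(O[Si](CC)(CC)CC)C(C)C | intermediate
32 | trimethylsilyl enol ether C7(OTMS)=C1(CH3) of 31 | CC=1C[C@H](OC(=O)c3ccc(O[Si](C)(C)C(C)(C)C)cc3)[C@@H]2[C@@](C)(CC=1O[Si](C)(C)C)[C@H](O[Si](C)(C)C(C)(C)C)C[C@@]2(O[Si](CC)(CC)CC)C(C)C | intermediate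
33 | tris-silylated target (2-methyl enone) | CC1=C[C@H](OC(=O)c3ccc(O[Si](C)(C)C(C)(C)C)cc3)[C@@H]2[C@@](C)(CC1=O)[C@H](O[Si](C)(C)C(C)(C)C)C[C@@]2(O[Si](CC)(CC)CC)C(C)C | intermediate
34 | CNP0199397.1 (3S,4S,5R,8R,10R) | CC1=C[C@H](OC(=O)c2ccc(O)cc2)[C@@H]2[C@@](C)(CC1=O)[C@H](O)C[C@@]2(O)C(C)C | target

**Step count**

Total: 22 steps. Longest linear sequence: 21 steps (steps 1–17 and 19–22); step 18 is a one-step branch.

**Steps most likely to fail**

Step 13. The oxidative cyclisation may stall at the fully substituted alkene terminus, the activated cyclopropane may be consumed unproductively before the alkyne engages, or the facial selectivity at C5 may be poor. Fallback (sets out from 14, returns at 21): the two rings are closed in separate events and ring A is made by olefin metathesis instead of from a cyclopropane. Enoate 14 is converted into its N-methoxy-N-methylamide F1 (MeNH(OMe)·HCl, iPrMgCl). But-3-enylmagnesium bromide then gives the (Z)-enone F2. Swern oxidation of the primary TES ether gives aldehyde F3, and Ohira–Bestmann homologation gives the enynone F4. Hydride-initiated reductive enyne cyclisation (Pd2(dba)3·CHCl3, P(o-tolyl)3, AcOH, Et3SiH) closes ring B onto the enone β-carbon, under the same allylic-strain control, to the exocyclic-methylene ketone F5. Ring-closing metathesis with the second-generation Hoveyda–Grubbs catalyst (toluene, 80 °C, loss of ethene) forms the C3=C4 bond and delivers ketone 21.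

Step 17. Borane may add from the face of the angular methyl group (cis ring fusion), or react sluggishly at the hindered ring-fusion alkene. Fallback (sets out from 24, returns at 30): C4 is set under thermodynamic control and C3 by hydride reduction and inversion. The wrong-face alcohol F6 (alone or mixed with 26) is oxidised with Dess–Martin periodinane to the cis-fused ketone F7; 26 gives F8 directly. DBU equilibrates C4 to the trans-fused ketone F8, which is expected to be the more stable epimer. NaBH4 reduction, with hydride expected anti to the angular methyl as in 6-oxo steroids, gives the C3-epimeric alcohol F9. Mitsunobu esterification with acid 29 (PPh3, DIAD) then installs the ester with inversion and gives 30.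

Step 6. Catalyst control at the new carbinol centre may be incomplete with the β-quaternary aldehyde, or the β-silyloxy group may be eliminated. Fallback (sets out from 10, returns at 12): the configuration is set by reduction instead of by addition. Lithium methyl propiolate (from 11 with LiN(iPr)2, THF, −78 °C) adds to 10 to give 12 together with its C4 epimer F10. Dess–Martin oxidation of the mixture gives ynone F11. Midland reduction with (R)-Alpine-borane, the alkynyl group acting as the small substituent, returns the 4R alcohol 12.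

**Further compounds**

F1 | step 13 | N-methoxy-N-methylamide of 14 | CON(C)C(=O)/C=C(/C)[C@H](O[Si](C)(C)C(C)(C)C)C[C@@](O[Si](CC)(CC)CC)(C(C)C)CO[Si](CC)(CC)CC
F2 | step 13 | (Z)-but-3-enyl enone | C=CCCC(=O)/C=C(/C)[C@H](O[Si](C)(C)C(C)(C)C)C[C@@](O[Si](CC)(CC)CC)(C(C)C)CO[Si](CC)(CC)CC
F3 | step 13 | enone aldehyde | C=CCCC(=O)/C=C(/C)[C@H](O[Si](C)(C)C(C)(C)C)C[C@@](O[Si](CC)(CC)CC)(C(C)C)C=O
F4 | step 13 | enynone | C=CCCC(=O)/C=C(/C)[C@H](O[Si](C)(C)C(C)(C)C)C[C@@](O[Si](CC)(CC)CC)(C(C)C)C#C
F5 | step 13 | ring B methylenecyclopentane ketone | C=C1[C@@](C)(CC(=O)CCC=C)[C@H](O[Si](C)(C)C(C)(C)C)C[C@@]1(O[Si](CC)(CC)CC)C(C)C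
F6 | step 17 | cis-fused alcohol (3R,4R), C3/C4 bis-epimer of 26 | CC1C[C@@H](O)[C@H]2[C@@](C)(CC13OCCO3)[C@H](O[Si](C)(C)C(C)(C)C)C[C@@]2(O[Si](CC)(CC)CC)C(C)C
F7 | step 17 | cis-fused C3 ketone (4S) | CC1CC(=O)[C@H]2[C@@](C)(CC13OCCO3)[C@H](O[Si](C)(C)C(C)(C)C)C[C@@]2(O[Si](CC)(CC)CC)C(C)C
F8 | step 17 | trans-fused C3 ketone (4R) | CC1CC(=O)[C@@H]2[C@@](C)(CC13OCCO3)[C@H](O[Si](C)(C)C(C)(C)C)C[C@@]2(O[Si](CC)(CC)CC)C(C)C
F9 | step 17 | trans-fused C3-epimeric alcohol (3R,4S) | CC1C[C@@H](O)[C@@H]2[C@@](C)(CC13OCCO3)[C@H](O[Si](C)(C)C(C)(C)C)C[C@@]2(O[Si](CC)(CC)CC)C(C)C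
F10 | step 6 | methyl (4S,6R)-4-hydroxy-6-(propan-2-yl)-6,7-bis(triethylsilyloxy)hept-2-ynoate (C4 epimer of 12) | COC(=O)C#C[C@@H](O)C[C@@](O[Si](CC)(CC)CC)(C(C)C)CO[Si](CC)(CC)CC
F11 | step 6 | methyl (6R)-4-oxo-6-(propan-2-yl)-6,7-bis(triethylsilyloxy)hept-2-ynoate | COC(=O)C#CC(=O)C[C@@](O[Si](CC)(CC)CC)(C(C)C)CO[Si](CC)(CC)CC
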